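**Retrosynthetic overview**
- Arene pieces: phenol 1 is O-benzylated to syringyl bromide 2; guaiacyl bromide 3 is bought; the only bought stereocentre is that of (R)-glycidol 4.
- C1–aryl disconnection: Grignard reagent 5 (from 3) adds to (S)-glycidaldehyde 6 (from 4) to give anti-epoxy alcohol 7; the epoxide stereocentre sets C1.
- C2–aryl disconnection (key): visible-light Ni/Ti arylative opening of 7 at its internal epoxide carbon with 2 gives diol 8; C1 sets C2 through a titanium 1,3-diolate ring.
- Twofold O-debenzylation of 8 gives target 9.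
- Rings: both benzene rings are bought and no ring is built; the bought oxirane is opened in the key step.

Assumption: bromide 3 and (R)-glycidol are catalogue items. C1 is the carbinol carbon bearing the guaiacyl ring, C2 the carbon bearing the syringyl ring, C3 the CH2OH carbon.

**Step 1**
Reactants: 1 4-bromo-2,6-dimethoxyphenol
Product: 2 2-(benzyloxy)-5-bromo-1,3-dimethoxybenzene
Conditions: BnBr (1.1 equiv), K2CO3, DMF, 60 °C
Reagents that add atoms: benzyl bromide, BrCc1ccccc1
Why: Williamson ether synthesis of an acidic phenol with a primary benzylic bromide; no stereocentre is involved.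

**Step 2**
Reactants: 3 1-(benzyloxy)-4-bromo-2-methoxybenzene; 4 (R)-glycidol
Product: 7 (R)-[4-(benzyloxy)-3-methoxyphenyl][(2S)-oxiran-2-yl]methanol, via aryl Grignard reagent 5 (not isolated), via (S)-glycidaldehyde 6 (not isolated)
Conditions: flask A: 3 (3.5 equiv), Mg turnings, THF, 40 °C; flask B: 4, (COCl)2, DMSO, CH2Cl2, −78 °C, then Et3N, −78 to −50 °C; A into B at −78 °C, 2 h; H2O quench at −78 °C; chromatography to remove the C1 epimer
Reagents that add atoms: none
Why: One-pot Swern oxidation and Grignard addition, in which 5 attacks 6 in the Felkin–Anh (polar) sense, anti to the epoxide C–O bond, so the bought epoxide stereocentre sets C1 as R in the anti isomer (expected about 3:1 over the syn epimer, which would lead to the enantiomeric series and is therefore separated here).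

**Step 3**
Reactants: 7 (R)-[4-(benzyloxy)-3-methoxyphenyl][(2S)-oxiran-2-yl]methanol; 2 2-(benzyloxy)-5-bromo-1,3-dimethoxybenzene
Product: 8 (1S,2S)-1-[4-(benzyloxy)-3-methoxyphenyl]-2-[4-(benzyloxy)-3,5-dimethoxyphenyl]propane-1,3-diol
Conditions: 2 (1.5 equiv), NiBr2·DME (10 mol %), 4,4′-di-tert-butyl-2,2′-bipyridine (12 mol %), Cp2TiCl2 (30 mol %), 4CzIPN (3 mol %), Et3N (4 equiv), THF–DMA 4:1, 450 nm LEDs, 20 °C; aqueous work-up
Reagents that add atoms: none
Why: Proposed new method: reduced 4CzIPN (from quenching of the excited dye by Et3N) turns Cp2TiCl2 into a trivalent titanium species that binds the hydroxyl and epoxide oxygens of 7 and opens the epoxide by homolysis of the internal C2–O bond, so the secondary C2 radical sits in a six-membered tetravalent titanium 1,3-diolate ring with the C1 aryl group equatorial; the aryl–nickel bromide complex formed from 2 and zerovalent nickel captures this radical on the face anti to the C1 aryl group, and reductive elimination from trivalent nickel gives the ring-trans (1,2-anti) product, i.e. C2 = S under control of C1 (C1 is untouched; its descriptor changes from R to S only because C2 no longer carries oxygen), after which Et3NH+ releases 8 and returns the titanium; closest known reaction type: the manganese-driven, branched-selective Ni/Ti reductive arylation of simple terminal epoxides and the Ni/Ti/photoredox arylation of styrene oxides and cyclic epoxides, none of which has been shown on a free 2,3-epoxy alcohol, as a light-driven branched opening of an aliphatic terminal epoxide, or with hydroxyl-templated 1,2-stereocontrol.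

**Step 4**
Reactants: 8 (1S,2S)-1-[4-(benzyloxy)-3-methoxyphenyl]-2-[4-(benzyloxy)-3,5-dimethoxyphenyl]propane-1,3-diol
Product: 9 (1S,2S)-2-(4-hydroxy-3,5-dimethoxyphenyl)-1-(4-hydroxy-3-methoxyphenyl)propane-1,3-diol
Conditions: H2 (1 atm), 10% Pd/C, EtOAc–EtOH 1:1, 20 °C, stopped at full conversion
Reagents that add atoms: none
Why: Catalytic hydrogenolysis cleaves the two aryl benzyl ethers much faster than the secondary benzylic C–OH bond under neutral conditions, and neither stereocentre is touched.

**Compound list**
1 | 4-bromo-2,6-dimethoxyphenol | COc1cc(Br)cc(OC)c1O | starting material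
2 | 2-(benzyloxy)-5-bromo-1,3-dimethoxybenzene | COc1cc(Br)cc(OC)c1OCc1ccccc1 | intermediate
3 | 1-(benzyloxy)-4-bromo-2-methoxybenzene | COc1cc(Br)ccc1OCc1ccccc1 | starting material
4 | (R)-glycidol, [(2R)-oxiran-2-yl]methanol | OC[C@@H]1CO1 | starting material
5 | [4-(benzyloxy)-3-methoxyphenyl]magnesium bromide | COc1cc([Mg]Br)ccc1OCc1ccccc1 | intermediate
6 | (S)-glycidaldehyde, (2S)-oxirane-2-carbaldehyde | O=C[C@@H]1CO1 | intermediate
7 | (R)-[4-(benzyloxy)-3-methoxyphenyl][(2S)-oxiran-2-yl]methanol | COc1cc([C@@H](O)[C@@H]2CO2)ccc1OCc1ccccc1 | intermediate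
8 | (1S,2S)-1-[4-(benzyloxy)-3-methoxyphenyl]-2-[4-(benzyloxy)-3,5-dimethoxyphenyl]propane-1,3-diol | COc1cc([C@@H](O)[C@H](CO)c2cc(OC)c(OCc3ccccc3)c(OC)c2)ccc1OCc1ccccc1 | intermediate
9 | (1S,2S)-2-(4-hydroxy-3,5-dimethoxyphenyl)-1-(4-hydroxy-3-methoxyphenyl)propane-1,3-diol | COc1cc([C@@H](O)[C@H](CO)c2cc(OC)c(O)c(OC)c2)ccc1O | target

**Step count**
Total steps: 4. Longest linear sequence: 3 (4 → 7 → 8 → 9; equally 1 → 2 → 8 → 9).

**Three steps most likely to fail**

Step 3 (the new light-driven arylative epoxide opening). Possible failures are opening at the terminal carbon through a halohydrin, deoxygenation to the allylic alcohol, simple reduction, slow oxidative addition of the electron-rich bromide 2, or low selectivity at C2. The fallback uses known reactions only, sets out from 7 and comes back at 8.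
- The epoxide of 7 is hydrolysed with aqueous NaOH in t-BuOH at 60 °C to (1R,2S)-1-[4-(benzyloxy)-3-methoxyphenyl]propane-1,2,3-triol F1. Hydroxide enters at the terminal carbon, and the C2 configuration no longer matters from here on.
- tBu2Si(OTf)2 and 2,6-lutidine close the six-membered silylene over the C1 and C3 oxygens to give (4R,5S)-4-[4-(benzyloxy)-3-methoxyphenyl]-2,2-di-tert-butyl-1,3,2-dioxasilinan-5-ol F2.
- The free ring hydroxyl is condensed with 5,7-di-tert-butyl-3-phenylbenzoxazolium tetrafluoroborate and pyridine to the 2-alkoxybenzoxazoline adduct F3, which is not isolated.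
- The established nickel/photoredox deoxygenative arylation with 2 (Ir(ppy)2(dtbbpy)PF6, NiBr2(dtbbpy), quinuclidine, DMA–MTBE, 450 nm) then gives (4S,5S)-4-[4-(benzyloxy)-3-methoxyphenyl]-5-[4-(benzyloxy)-3,5-dimethoxyphenyl]-2,2-di-tert-butyl-1,3,2-dioxasilinane F4. The ring radical is arylated anti to the neighbouring aryl group.
- HF·pyridine in THF removes the silylene and gives 8.

Step 2 (one-pot oxidation and aryl addition). The anti:syn ratio is expected to be modest (about 3:1), and the one-pot protocol wastes Grignard reagent. The fallback sets out from 7 as obtained (mixed with its C1 epimer) and comes back at 7.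
- The mixture is oxidised with MnO2 in CH2Cl2 at 20 °C to the single ketone [4-(benzyloxy)-3-methoxyphenyl][(2S)-oxiran-2-yl]methanone F5.
- F5 is reduced with Zn(BH4)2 in Et2O at −30 °C. Hydride adds to the zinc chelate of the carbonyl and epoxide oxygens from the face away from the epoxide CH2; this is the established anti-selective reduction of α,β-epoxy ketones and returns 7 as one diastereomer.
- C1 is then set by ketone reduction instead of by aryl addition.

Step 4 (hydrogenolysis). The risk is loss of the benzylic C1 hydroxyl once the para-phenol is free. The fallback sets out from 8 and comes back at 9.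
- The 1,3-diol of 8 is tied up with tBu2Si(OTf)2 and 2,6-lutidine as the silylene F4 (the same compound as in the step 3 fallback).
- The benzyl ethers are hydrogenolysed there (H2, Pd/C, EtOAc), where the benzylic oxygen is a ring silyl ether, to give (4S,5S)-2,2-di-tert-butyl-5-(4-hydroxy-3,5-dimethoxyphenyl)-4-(4-hydroxy-3-methoxyphenyl)-1,3,2-dioxasilinane F6.
- HF·pyridine in THF at 0 °C frees the diol and gives 9.

**Further compounds**
F1 | step 3 | (1R,2S)-1-[4-(benzyloxy)-3-methoxyphenyl]propane-1,2,3-triol | COc1cc([C@@H](O)[C@@H](O)CO)ccc1OCc1ccccc1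
F2 | step 3 | (4R,5S)-4-[4-(benzyloxy)-3-methoxyphenyl]-2,2-di-tert-butyl-1,3,2-dioxasilinan-5-ol | COc1cc([C@H]2O[Si](C(C)(C)C)(C(C)(C)C)OC[C@@H]2O)ccc1OCc1ccccc1
F3 | step 3 | 2-{[(4R,5S)-4-[4-(benzyloxy)-3-methoxyphenyl]-2,2-di-tert-butyl-1,3,2-dioxasilinan-5-yl]oxy}-5,7-di-tert-butyl-3-phenyl-2,3-dihydro-1,3-benzoxazole | COc1cc([C@H]2O[Si](C(C)(C)C)(C(C)(C)C)OC[C@@H]2OC2Oc3c(cc(cc3C(C)(C)C)C(C)(C)C)N2c2ccccc2)ccc1OCc1ccccc1
F4 | step 3 | (4S,5S)-4-[4-(benzyloxy)-3-methoxyphenyl]-5-[4-(benzyloxy)-3,5-dimethoxyphenyl]-2,2-di-tert-butyl-1,3,2-dioxasilinane | COc1cc([C@H]2O[Si](C(C)(C)C)(C(C)(C)C)OC[C@@H]2c2cc(OC)c(OCc3ccccc3)c(OC)c2)ccc1OCc1ccccc1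
F5 | step 2 | [4-(benzyloxy)-3-methoxyphenyl][(2S)-oxiran-2-yl]methanone | COc1cc(C(=O)[C@@H]2CO2)ccc1OCc1ccccc1
F6 | step 4 | (4S,5S)-2,2-di-tert-butyl-5-(4-hydroxy-3,5-dimethoxyphenyl)-4-(4-hydroxy-3-methoxyphenyl)-1,3,2-dioxasilinane | COc1cc([C@H]2O[Si](C(C)(C)C)(C(C)(C)C)OC[C@@H]2c2cc(OC)c(O)c(OC)c2)ccc1O
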